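The rate constants were set for the occasion.

If you charge more D to get more free E, the D you add also takes E away.

common to all: Q 0.200 M; time 6.0 h

| run | D |
|---|---|
| dusk | 0.0080 M |
| noon | 0.020 M |
| autumn | 0.060 M |
| summer | 0.20 M |

    D + E ⇌ D.E, settled at all times (K1 = 70 L mol⁻¹)
    J + Q ⇌ L + E (K2 = 0.476, k2 = 0.00238 L mol⁻¹ s⁻¹)
    Z + Q ⇌ L + J (K3 = 3.09, k3 = 5.39 × 10⁻⁴ L mol⁻¹ s⁻¹)
    D + Q ⇌ L + X (K4 = 0.34, k4 = 0.00144 L mol⁻¹ s⁻¹)
    X + Q ⇌ L + Z (K5 = 1.32, k5 = 0.00124 L mol⁻¹ s⁻¹)

- [E] (only what is free in solution) at the end for dusk, noon, autumn, summer, in this order
- how that number moves from the first to the last of them (hardly changes / falls all the way / falls, then rises / rises all the way / rises, then falls)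

- percentages count the D that a species holds: one D.E counts as two
- E is meant together with its D.E
- in an amount of E, one D.E counts as one E
- the concentration of E that is asked is that of its free form alone
- "hardly changes" means that all values lie within two and a half points (for a concentration: within two and a half percent of the largest)
- run time (dusk): 6.0 h

D and E meet in a fast balance, so the rate of parking, as D.E, equals the rate of release. Divide one by the other and time drops out: c(D.E)/c(E) equals 70 L mol⁻¹ times c(D). I call this the parking ratio; in the summer flask, at the charged c(D), it is 14.0. The share of E left free is one over one plus that ratio.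

For my own reckoning, the half-lives of the four exchanges at dusk, each by its forward rate alone with the other concentrations as charged, add up to 3.64 h, shorter than the run of 6.0 h, but not by much. So I let half of the D reach E in each flask. In the summer flask, though, each E costs 4 Q, and Q is the limiting reagent: its charge pays for 25.0% of the D, so I use that share there. With the charged c(D), this gives, as ratio, free share and reckoned c(E):

- dusk: 0.560, 64.1%, 0.00256 M
- noon: 1.40, 41.7%, 0.00417 M
- autumn: 4.20, 19.2%, 0.00577 M
- summer: 14.0, 6.67%, 0.00333 M

Read down the free shares and they shrink with every flask. Read down the last column and my reckoned c(E) still climbs to autumn, the charge growing faster than the parking factor. In my reckoning summer drops below autumn, where the share paid for by Q is the smaller one. So I commit to a row that rises, then falls, with its top at autumn.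

The forecast gives 0.0037 M, 0.0058 M, 0.0032 M and 0.0014 M, also rises, then falls, holding that “leftover D traps much of the E as D.E”.

The flasks end at 0.00367 M, 0.00532 M, 0.00394 M and 0.00115 M: rises, then falls, as I reckoned, but with the top at noon, not at autumn, and the row turns at 0.024 M.

My ratio used the charged D, but the summer flask ends with 64.0% of it, so its ratio is 8.96. E, free and parked together, stands at 5.73% of the D charged, and the ratio keeps 0.00115 M of it free. The autumn flask, with ratio 1.32 and E at 15.2%, keeps 0.00394 M free. Parking is a part of the fall in the summer flask: without it, that flask ends at 0.00384 M rather than 0.00115 M, a factor of 3.33. In the dusk flask the largest single effect among those tried is the length of the run: ten times as long, it gives 0.00575 M rather than 0.00367 M.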